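**Retrosynthetic overview**

- Acredinone B is cut at the ArCH2–C(=O)Ar bond into a benzylzinc chloride (ring B half) and a benzaldehyde (ring C half), joined by addition and then oxidation of the carbinol; both halves come from one benzylic alcohol.
- The route rests on this feature: ring B (carrying the CH2) and ring C (carrying the bridge C=O) are the same pentasubstituted benzene. Going round from the aroyl-bearing carbon it reads C–OH, C–H, C–CH3, C–OCH3, C–(bridge carbon), a hydroquinone with OH beside the aroyl carbon and OCH3 para to it.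
- That ring is made by [4+2] addition of a 4-methyl-2-silyloxyfuran (O1, C2–OSi, C3–H, C4–CH3, C5–H) across an aroyl ynone, followed by opening of the oxygen bridge. The furan oxygen becomes the OH that is methylated; the silyloxy oxygen becomes the OH beside the ketone.
- Ring order: rings A and D (2,6-dimethoxyphenyl) are bought with the aldehyde; the ring B/C benzene is the only ring formed (step 4) and is used twice.

Key step: step 4

Remark on the chemistry: the far end of the alkyne carries CH2OTBS (TBS = tert-butyldimethylsilyl) and not a bare methyl, because that carbon must become CH2 in ring B and C=O in ring C, and later oxidation could not tell it from the other ring methyl. The two carbinol intermediates are racemic and are oxidised away; the target is achiral.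

**Route**

Step 1
Reactants: 1 4-methylfuran-2(5H)-one
Product: 2 tert-butyldimethyl[(4-methylfuran-2-yl)oxy]silane
Conditions: TBSOTf, Et3N, CH2Cl2, 0 °C → rt
Reagents that add atoms: tert-butyldimethylsilyl trifluoromethanesulfonate, CC(C)(C)[Si](C)(C)OS(=O)(=O)C(F)(F)F
Why: Soft enolisation of the butenolide at C5 and O-silylation of the dienolate gives the aromatic 2-silyloxyfuran, the standard silyl dienol ether formation from butenolides.

Step 2
Reactants: 3 tert-butyldimethyl(prop-2-yn-1-yloxy)silane; 4 2,6-dimethoxybenzaldehyde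
Product: 6 4-[(tert-butyldimethylsilyl)oxy]-1-(2,6-dimethoxyphenyl)but-2-yn-1-ol (racemic), via lithium acetylide 5 (not isolated)
Conditions: n-BuLi, THF, −78 °C; then 4, −78 → 0 °C; aq. NH4Cl
Reagents that add atoms: none
Why: 1,2-Addition of a lithium acetylide to a non-enolisable aryl aldehyde; the new carbinol centre is racemic and is removed in step 3.

Step 3
Reactants: 6 4-[(tert-butyldimethylsilyl)oxy]-1-(2,6-dimethoxyphenyl)but-2-yn-1-ol
Product: 7 4-[(tert-butyldimethylsilyl)oxy]-1-(2,6-dimethoxyphenyl)but-2-yn-1-one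
Conditions: MnO2, CH2Cl2, rt
Reagents that add atoms: none
Why: MnO2 oxidation of an alcohol that is both benzylic and propargylic gives the ynone under neutral conditions that leave the silyl ether alone.

Step 4
Reactants: 2 tert-butyldimethyl[(4-methylfuran-2-yl)oxy]silane; 7 4-[(tert-butyldimethylsilyl)oxy]-1-(2,6-dimethoxyphenyl)but-2-yn-1-one
Product: 9 [6-(tert-butyldimethylsilyloxy)-2-{[(tert-butyldimethylsilyl)oxy]methyl}-3-hydroxy-4-methylphenyl](2,6-dimethoxyphenyl)methanone, via oxanorbornadiene cycloadduct 8 (not isolated)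
Conditions: 2 (1.5 equiv), PhMe, 90 °C, sealed tube, Ar; bridge opening in situ
Reagents that add atoms: none
Why: The donor oxygen at furan C2 and the methyl at C4 put the largest HOMO coefficient at C5, and the ketone puts the largest LUMO coefficient at the alkyne carbon remote from it, so a polarised, asynchronous [4+2] cycloaddition joins C5 to the CH2OTBS-bearing alkyne carbon and C2 to the aroyl-bearing one, giving the 7-oxanorbornadiene 8. In 8 the bridge C–O bond at the ketal bridgehead ionises to a silyloxycarbenium ion and loss of the proton at the other bridgehead aromatises the ring, so the bridge oxygen ends as a free OH beside the CH2OTBS carbon and the silyl ether ends beside the aroyl carbon. The closest known reaction type is the Diels–Alder reaction of 2-silyloxyfurans with acetylenic ketones and esters, which gives hydroquinone monosilyl ethers. The one ring closed is the six-membered carbocycle, closed by intermolecular cycloaddition through the bonds furan C2–alkyne C2 and furan C5–alkyne C3; the two bridgehead stereocentres of 8 vanish on aromatisation, so no stereocontrol is needed. The selectivity needed is regiochemical and is secured by the matched polarisation of the two partners; because only one of the two oxygens carries silicon, the other can later be methylated alone.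

Step 5
Reactants: 9 [6-(tert-butyldimethylsilyloxy)-2-{[(tert-butyldimethylsilyl)oxy]methyl}-3-hydroxy-4-methylphenyl](2,6-dimethoxyphenyl)methanone
Product: 10 [6-(tert-butyldimethylsilyloxy)-2-{[(tert-butyldimethylsilyl)oxy]methyl}-3-methoxy-4-methylphenyl](2,6-dimethoxyphenyl)methanone
Conditions: MeI, K2CO3, anhydrous acetone, rt → 40 °C
Reagents that add atoms: iodomethane, CI
Why: Williamson methylation of the only free phenol; in anhydrous acetone both silyl ethers should stay in place.

Step 6
Reactants: 10 [6-(tert-butyldimethylsilyloxy)-2-{[(tert-butyldimethylsilyl)oxy]methyl}-3-methoxy-4-methylphenyl](2,6-dimethoxyphenyl)methanone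
Product: 11 [6-(tert-butyldimethylsilyloxy)-2-(hydroxymethyl)-3-methoxy-4-methylphenyl](2,6-dimethoxyphenyl)methanone
Conditions: AcOH/THF/H2O (3:1:1), rt
Reagents that add atoms: none
Why: Acid-catalysed hydrolysis of silyl ethers cleaves a primary alkyl TBS ether much faster than an aryl TBS ether, and the ketone, flanked by four ortho substituents, should not be trapped as a cyclic hemiketal.

Step 7
Reactants: 11 [6-(tert-butyldimethylsilyloxy)-2-(hydroxymethyl)-3-methoxy-4-methylphenyl](2,6-dimethoxyphenyl)methanone (one portion)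
Product: 12 3-(tert-butyldimethylsilyloxy)-2-(2,6-dimethoxybenzoyl)-6-methoxy-5-methylbenzaldehyde
Conditions: Dess–Martin periodinane, CH2Cl2, 0 °C → rt
Reagents that add atoms: none
Why: Dess–Martin oxidation takes a primary benzylic alcohol to the aldehyde without over-oxidation and leaves the aryl silyl ether intact.

Step 8
Reactants: 11 [6-(tert-butyldimethylsilyloxy)-2-(hydroxymethyl)-3-methoxy-4-methylphenyl](2,6-dimethoxyphenyl)methanone (second portion)
Product: 13 [6-(tert-butyldimethylsilyloxy)-2-(chloromethyl)-3-methoxy-4-methylphenyl](2,6-dimethoxyphenyl)methanone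
Conditions: PPh3/NCS (premixed), CH2Cl2, 0 °C → rt
Reagents that add atoms: N-chlorosuccinimide, O=C1CCC(=O)N1Cl
Why: Appel-type chlorination through the alkoxyphosphonium salt, with chloride displacing at the primary benzylic carbon under neutral conditions; premixing the reagents keeps free NCS away from the electron-rich ring.

Step 9
Reactants: 13 [6-(tert-butyldimethylsilyloxy)-2-(chloromethyl)-3-methoxy-4-methylphenyl](2,6-dimethoxyphenyl)methanone; 12 3-(tert-butyldimethylsilyloxy)-2-(2,6-dimethoxybenzoyl)-6-methoxy-5-methylbenzaldehyde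
Product: 15 1,2-bis[3-(tert-butyldimethylsilyloxy)-2-(2,6-dimethoxybenzoyl)-6-methoxy-5-methylphenyl]ethan-1-ol (racemic), via benzylzinc chloride 14 (not isolated)
Conditions: Zn dust, LiCl, THF, 25 °C; then 12, MgCl2, THF, 0 → 25 °C; aq. NH4Cl
Reagents that add atoms: none
Why: LiCl-assisted zinc insertion into a benzylic chloride gives a benzylzinc reagent that tolerates the hindered diaryl ketones and, with MgCl2 activation, adds only to the aldehyde (Barbier-type 1,2-addition); the carbinol is racemic and is removed in step 10.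

Step 10
Reactants: 15 1,2-bis[3-(tert-butyldimethylsilyloxy)-2-(2,6-dimethoxybenzoyl)-6-methoxy-5-methylphenyl]ethan-1-ol
Product: 16 1,2-bis[3-(tert-butyldimethylsilyloxy)-2-(2,6-dimethoxybenzoyl)-6-methoxy-5-methylphenyl]ethan-1-one
Conditions: Dess–Martin periodinane, CH2Cl2, 0 °C → rt
Reagents that add atoms: none
Why: Dess–Martin oxidation of the secondary benzylic alcohol gives the aryl benzyl ketone under near-neutral conditions, avoiding the strong acid or base that could cyclise the keto–CH2–aryl–ketone array.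

Step 11
Reactants: 16 1,2-bis[3-(tert-butyldimethylsilyloxy)-2-(2,6-dimethoxybenzoyl)-6-methoxy-5-methylphenyl]ethan-1-one
Product: 17 acredinone B, 1,2-bis[2-(2,6-dimethoxybenzoyl)-3-hydroxy-6-methoxy-5-methylphenyl]ethan-1-one
Conditions: Bu4NF, AcOH, THF, 0 °C
Reagents that add atoms: none
Why: Fluoride cleaves both aryl silyl ethers, and the acetic acid buffer keeps the medium from enolising the CH2 next to the ketone, so no aldol closure onto a neighbouring aroyl group should occur.

**Compound list**

1 | 4-methylfuran-2(5H)-one | CC1=CC(=O)OC1 | starting material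
2 | tert-butyldimethyl[(4-methylfuran-2-yl)oxy]silane | Cc1coc(O[Si](C)(C)C(C)(C)C)c1 | intermediate
3 | tert-butyldimethyl(prop-2-yn-1-yloxy)silane | C#CCO[Si](C)(C)C(C)(C)C | starting material
4 | 2,6-dimethoxybenzaldehyde | COc1cccc(OC)c1C=O | starting material
5 | {3-[(tert-butyldimethylsilyl)oxy]prop-1-yn-1-yl}lithium (not isolated) | [Li]C#CCO[Si](C)(C)C(C)(C)C | intermediate
6 | 4-[(tert-butyldimethylsilyl)oxy]-1-(2,6-dimethoxyphenyl)but-2-yn-1-ol (racemic) | COc1cccc(OC)c1C(O)C#CCO[Si](C)(C)C(C)(C)C | intermediate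
7 | 4-[(tert-butyldimethylsilyl)oxy]-1-(2,6-dimethoxyphenyl)but-2-yn-1-one | COc1cccc(OC)c1C(=O)C#CCO[Si](C)(C)C(C)(C)C | intermediate
8 | [1-(tert-butyldimethylsilyloxy)-3-{[(tert-butyldimethylsilyl)oxy]methyl}-5-methyl-7-oxabicyclo[2.2.1]hepta-2,5-dien-2-yl](2,6-dimethoxyphenyl)methanone (racemic, relative configuration fixed by the bridge; not isolated) | CC1=CC2(O[Si](C)(C)C(C)(C)C)OC1C(CO[Si](C)(C)C(C)(C)C)=C2C(=O)c1c(OC)cccc1OC | intermediate
9 | [6-(tert-butyldimethylsilyloxy)-2-{[(tert-butyldimethylsilyl)oxy]methyl}-3-hydroxy-4-methylphenyl](2,6-dimethoxyphenyl)methanone | COc1cccc(OC)c1C(=O)c1c(O[Si](C)(C)C(C)(C)C)cc(C)c(O)c1CO[Si](C)(C)C(C)(C)C | intermediate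
10 | [6-(tert-butyldimethylsilyloxy)-2-{[(tert-butyldimethylsilyl)oxy]methyl}-3-methoxy-4-methylphenyl](2,6-dimethoxyphenyl)methanone | COc1cccc(OC)c1C(=O)c1c(O[Si](C)(C)C(C)(C)C)cc(C)c(OC)c1CO[Si](C)(C)C(C)(C)C | intermediate
11 | [6-(tert-butyldimethylsilyloxy)-2-(hydroxymethyl)-3-methoxy-4-methylphenyl](2,6-dimethoxyphenyl)methanone | COc1cccc(OC)c1C(=O)c1c(O[Si](C)(C)C(C)(C)C)cc(C)c(OC)c1CO | intermediate
12 | 3-(tert-butyldimethylsilyloxy)-2-(2,6-dimethoxybenzoyl)-6-methoxy-5-methylbenzaldehyde | COc1cccc(OC)c1C(=O)c1c(O[Si](C)(C)C(C)(C)C)cc(C)c(OC)c1C=O | intermediate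
13 | [6-(tert-butyldimethylsilyloxy)-2-(chloromethyl)-3-methoxy-4-methylphenyl](2,6-dimethoxyphenyl)methanone | COc1cccc(OC)c1C(=O)c1c(O[Si](C)(C)C(C)(C)C)cc(C)c(OC)c1CCl | intermediate
14 | {[3-(tert-butyldimethylsilyloxy)-2-(2,6-dimethoxybenzoyl)-6-methoxy-5-methylphenyl]methyl}zinc chloride (not isolated) | COc1cccc(OC)c1C(=O)c1c(O[Si](C)(C)C(C)(C)C)cc(C)c(OC)c1C[Zn]Cl | intermediate
15 | 1,2-bis[3-(tert-butyldimethylsilyloxy)-2-(2,6-dimethoxybenzoyl)-6-methoxy-5-methylphenyl]ethan-1-ol (racemic) | COc1cccc(OC)c1C(=O)c1c(O[Si](C)(C)C(C)(C)C)cc(C)c(OC)c1CC(O)c1c(OC)c(C)cc(O[Si](C)(C)C(C)(C)C)c1C(=O)c1c(OC)cccc1OC | intermediate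
16 | 1,2-bis[3-(tert-butyldimethylsilyloxy)-2-(2,6-dimethoxybenzoyl)-6-methoxy-5-methylphenyl]ethan-1-one | COc1cccc(OC)c1C(=O)c1c(O[Si](C)(C)C(C)(C)C)cc(C)c(OC)c1CC(=O)c1c(OC)c(C)cc(O[Si](C)(C)C(C)(C)C)c1C(=O)c1c(OC)cccc1OC | intermediate
17 | acredinone B, 1,2-bis[2-(2,6-dimethoxybenzoyl)-3-hydroxy-6-methoxy-5-methylphenyl]ethan-1-one | COc1cccc(OC)c1C(=O)c1c(O)cc(C)c(OC)c1CC(=O)c1c(OC)c(C)cc(O)c1C(=O)c1c(OC)cccc1OC | target

**Step count**

Total: 11 steps. Longest linear sequence: 9 steps (steps 2, 3, 4, 5, 6, 8, 9, 10, 11, counted from 3 and 4).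

**Steps most likely to fail**

Step 4. The alkyne is disubstituted and carries a twisted, hindered aroyl group. The cycloaddition may be slower than the decomposition of the silyloxyfuran, the regiochemistry may leak, or the silyl group may move between the two oxygens while the bridge opens. The fallback takes the hindered aroyl group out of the dienophile and brings it in afterwards through a phthalide; it sets out from 3 and 2 and returns at 11.
- Lithium acetylide 5 (from 3 and n-BuLi) is quenched with methyl chloroformate to give methyl 4-[(tert-butyldimethylsilyl)oxy]but-2-ynoate F1, a small and strongly polarised dienophile.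
- Heating F1 with 2 in PhMe should give, through the bridged adduct methyl 1-(tert-butyldimethylsilyloxy)-3-{[(tert-butyldimethylsilyl)oxy]methyl}-5-methyl-7-oxabicyclo[2.2.1]hepta-2,5-diene-2-carboxylate F2, the phenol methyl 6-(tert-butyldimethylsilyloxy)-2-{[(tert-butyldimethylsilyl)oxy]methyl}-3-hydroxy-4-methylbenzoate F3.
- Methylation (MeI, K2CO3, acetone) gives methyl 6-(tert-butyldimethylsilyloxy)-2-{[(tert-butyldimethylsilyl)oxy]methyl}-3-methoxy-4-methylbenzoate F4.
- TsOH in wet THF removes the alkyl silyl group and the freed alcohol lactonises to 7-(tert-butyldimethylsilyloxy)-4-methoxy-5-methylisobenzofuran-1(3H)-one F5.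
- (2,6-Dimethoxyphenyl)lithium F6 (1,3-dimethoxybenzene, n-BuLi, THF) is added at −78 °C to the lactone carbonyl; the addition stops at the hemiketal alkoxide, and work-up gives keto alcohol 11.

Step 9. Zinc insertion may be accompanied by Wurtz-type homocoupling of the benzylic chloride, and addition between two ortho,ortho-disubstituted partners may be sluggish. The fallback replaces the organozinc by a sulfone-stabilised carbanion; it sets out from 13 and 12 and returns at 16, so step 10 is not needed.
- 13 and PhSO2Na in DMF give [6-(tert-butyldimethylsilyloxy)-3-methoxy-4-methyl-2-(phenylsulfonylmethyl)phenyl](2,6-dimethoxyphenyl)methanone F7.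
- LiN(SiMe3)2 in THF at −78 °C gives the lithiated sulfone F8, which adds to 12 to give the β-hydroxy sulfone 1,2-bis[3-(tert-butyldimethylsilyloxy)-2-(2,6-dimethoxybenzoyl)-6-methoxy-5-methylphenyl]-2-(phenylsulfonyl)ethan-1-ol F9 (mixture of diastereomers).
- Dess–Martin oxidation gives the β-keto sulfone 1,2-bis[3-(tert-butyldimethylsilyloxy)-2-(2,6-dimethoxybenzoyl)-6-methoxy-5-methylphenyl]-2-(phenylsulfonyl)ethan-1-one F10.
- Reductive desulfonylation with Zn in AcOH/THF gives 16.

Step 5. The phenoxide may pull the aryl silyl group off (silyl transfer between oxygens), and the freed phenol would then be methylated as well. The fallback drops the silyl group on purpose and relies on hydrogen bonding of the OH beside the ketone; it sets out from 9 and returns at 10.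
- K2CO3 in MeOH cleaves only the aryl silyl ether and gives the hydroquinone [2-{[(tert-butyldimethylsilyl)oxy]methyl}-3,6-dihydroxy-4-methylphenyl](2,6-dimethoxyphenyl)methanone F11.
- One equivalent of MeI with K2CO3 in acetone under argon methylates the OH that is not chelated to the ketone and gives [2-{[(tert-butyldimethylsilyl)oxy]methyl}-6-hydroxy-3-methoxy-4-methylphenyl](2,6-dimethoxyphenyl)methanone F12.
- TBSOTf and 2,6-lutidine in CH2Cl2 put the silyl group back on the chelated phenol and give 10.

**Further compounds**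

F1 | step 4 | methyl 4-[(tert-butyldimethylsilyl)oxy]but-2-ynoate | COC(=O)C#CCO[Si](C)(C)C(C)(C)C
F2 | step 4 | methyl 1-(tert-butyldimethylsilyloxy)-3-{[(tert-butyldimethylsilyl)oxy]methyl}-5-methyl-7-oxabicyclo[2.2.1]hepta-2,5-diene-2-carboxylate (racemic, not isolated) | CC1=CC2(O[Si](C)(C)C(C)(C)C)OC1C(CO[Si](C)(C)C(C)(C)C)=C2C(=O)OC
F3 | step 4 | methyl 6-(tert-butyldimethylsilyloxy)-2-{[(tert-butyldimethylsilyl)oxy]methyl}-3-hydroxy-4-methylbenzoate | COC(=O)c1c(O[Si](C)(C)C(C)(C)C)cc(C)c(O)c1CO[Si](C)(C)C(C)(C)C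
F4 | step 4 | methyl 6-(tert-butyldimethylsilyloxy)-2-{[(tert-butyldimethylsilyl)oxy]methyl}-3-methoxy-4-methylbenzoate | COC(=O)c1c(O[Si](C)(C)C(C)(C)C)cc(C)c(OC)c1CO[Si](C)(C)C(C)(C)C
F5 | step 4 | 7-(tert-butyldimethylsilyloxy)-4-methoxy-5-methylisobenzofuran-1(3H)-one | O=C1OCc2c(OC)c(C)cc(O[Si](C)(C)C(C)(C)C)c12
F6 | step 4 | (2,6-dimethoxyphenyl)lithium | COc1cccc(OC)c1[Li]
F7 | step 9 | [6-(tert-butyldimethylsilyloxy)-3-methoxy-4-methyl-2-(phenylsulfonylmethyl)phenyl](2,6-dimethoxyphenyl)methanone | COc1cccc(OC)c1C(=O)c1c(O[Si](C)(C)C(C)(C)C)cc(C)c(OC)c1CS(=O)(=O)c1ccccc1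
F8 | step 9 | lithiated sulfone, {[3-(tert-butyldimethylsilyloxy)-2-(2,6-dimethoxybenzoyl)-6-methoxy-5-methylphenyl](phenylsulfonyl)methyl}lithium (not isolated) | COc1cccc(OC)c1C(=O)c1c(O[Si](C)(C)C(C)(C)C)cc(C)c(OC)c1C([Li])S(=O)(=O)c1ccccc1
F9 | step 9 | 1,2-bis[3-(tert-butyldimethylsilyloxy)-2-(2,6-dimethoxybenzoyl)-6-methoxy-5-methylphenyl]-2-(phenylsulfonyl)ethan-1-ol (mixture of diastereomers) | COc1cccc(OC)c1C(=O)c1c(O[Si](C)(C)C(C)(C)C)cc(C)c(OC)c1C(S(=O)(=O)c1ccccc1)C(O)c1c(OC)c(C)cc(O[Si](C)(C)C(C)(C)C)c1C(=O)c1c(OC)cccc1OC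
F10 | step 9 | 1,2-bis[3-(tert-butyldimethylsilyloxy)-2-(2,6-dimethoxybenzoyl)-6-methoxy-5-methylphenyl]-2-(phenylsulfonyl)ethan-1-one (racemic) | COc1cccc(OC)c1C(=O)c1c(O[Si](C)(C)C(C)(C)C)cc(C)c(OC)c1C(S(=O)(=O)c1ccccc1)C(=O)c1c(OC)c(C)cc(O[Si](C)(C)C(C)(C)C)c1C(=O)c1c(OC)cccc1OC
F11 | step 5 | [2-{[(tert-butyldimethylsilyl)oxy]methyl}-3,6-dihydroxy-4-methylphenyl](2,6-dimethoxyphenyl)methanone | COc1cccc(OC)c1C(=O)c1c(O)cc(C)c(O)c1CO[Si](C)(C)C(C)(C)C
F12 | step 5 | [2-{[(tert-butyldimethylsilyl)oxy]methyl}-6-hydroxy-3-methoxy-4-methylphenyl](2,6-dimethoxyphenyl)methanone | COc1cccc(OC)c1C(=O)c1c(O)cc(C)c(OC)c1CO[Si](C)(C)C(C)(C)C
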